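**Strategy.** The ring is numbered C1 (alkene carbon carrying C7H2–O-tiglate), C2 (ketone), C3 (OAc), C4 (isopropyl), C5 (O-tiglate), C6 (vinylic CH). Its C7–C1(=C6)–C2=O unit is the allylically transposed form of a Morita–Baylis–Hillman adduct, so the ring is disconnected at C1–C6. One phosphine-catalysed operation joins the α-carbon C1 of a vinyl ketone to a tethered C6 aldehyde, closing the six-membered ring and leaving a C6 hydroxyl that is later tigloylated and shifted to C7. The precursor is the open chain C7=C1–C2(=O)–C3H(OAc)–C4H(iPr)–C5H(O-tiglate)–C6HO, whose stereocentres come from an anti-aldol (C4, C5) and a Felkin addition (C3).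

Key step: step 7

Remark: the cis C4/C5 pair of the ring corresponds to an anti aldol in the open chain (C4 S, C5 R in the adduct). The (S)-N-acylthiazolidinethione is assumed to give the anti adduct whose α-centre matches the boron syn-aldol of the same auxiliary; if the opposite sense were found, the (R)-auxiliary would be used with no other change. Aldehyde 4 is used anhydrous (extracted from its commercial aqueous solution, dried, distilled).

**Step 1**
Reactants: 1 (S)-4-benzyl-1,3-thiazolidine-2-thione; 2 3-methylbutanoyl chloride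
Product: 3 (S)-4-benzyl-3-(3-methylbutanoyl)-1,3-thiazolidine-2-thione
Conditions: Et3N, DMAP (cat.), CH2Cl2, 0 °C to rt
Reagents that add atoms: none
Why: N-acylation of the thiazolidinethione nitrogen by the acid chloride under amine base with DMAP catalysis is the standard way to load this auxiliary and touches no stereocentre.

**Step 2**
Reactants: 3 (S)-4-benzyl-3-(3-methylbutanoyl)-1,3-thiazolidine-2-thione; 4 2,2-dimethoxyacetaldehyde
Product: 6 (S)-4-benzyl-3-[(2S,3R)-3-hydroxy-4,4-dimethoxy-2-(propan-2-yl)butanoyl]-1,3-thiazolidine-2-thione, via trimethylsilyl ether 5 (not isolated)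
Conditions: MgBr2·OEt2 (10 mol%), Et3N, Me3SiCl, EtOAc, rt; then 1 M HCl/THF, rt
Reagents that add atoms: none
Why: Magnesium-halide-catalysed direct anti-aldol of an N-acylthiazolidinethione (soft enolisation by Et3N at magnesium, turnover by O-silylation), in which the (Z)-enolate reacts through a boat-like transition state on the face away from the benzyl group, which should set C4 as S and C5 as R (anti), while the acceptor, whose only α-hydrogen sits on the acetal carbon, behaves as a non-enolisable aldehyde.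

**Step 3**
Reactants: 6 (S)-4-benzyl-3-[(2S,3R)-3-hydroxy-4,4-dimethoxy-2-(propan-2-yl)butanoyl]-1,3-thiazolidine-2-thione; 7 tiglic acid
Product: 9 (2R,3S)-4-[(S)-4-benzyl-2-sulfanylidene-1,3-thiazolidin-3-yl]-1,1-dimethoxy-4-oxo-3-(propan-2-yl)butan-2-yl (E)-2-methylbut-2-enoate, via mixed anhydride 8 (not isolated)
Conditions: 7, 2,4,6-Cl3C6H2COCl, Et3N, toluene, rt; then 6, DMAP (0.2 equiv), rt
Reagents that add atoms: none
Why: Yamaguchi esterification, in which DMAP transfers the tigloyl group from mixed anhydride 8 to the hindered C5 hydroxyl with retention at C5, while allylic 1,3-strain in the imide keeps C4–H out of conjugation so that β-elimination of the new ester should be slow.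

**Step 4**
Reactants: 9 (2R,3S)-4-[(S)-4-benzyl-2-sulfanylidene-1,3-thiazolidin-3-yl]-1,1-dimethoxy-4-oxo-3-(propan-2-yl)butan-2-yl (E)-2-methylbut-2-enoate
Product: 10 (2R,3S)-3-formyl-1,1-dimethoxy-4-methylpentan-2-yl (E)-2-methylbut-2-enoate
Conditions: i-Bu2AlH (1.1 equiv), CH2Cl2, −78 °C; aq. potassium sodium tartrate; used crude at once
Reagents that add atoms: none
Why: Direct reductive cleavage of the auxiliary, in which hydride adds to the activated N-acylthiazolidinethione to give an aluminium hemiaminal that is stable at −78 °C and collapses to the aldehyde on work-up, this carbonyl being far more electrophilic than the hindered conjugated tiglate, and the non-basic conditions leave C4 intact.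

**Step 5**
Reactants: 10 (2R,3S)-3-formyl-1,1-dimethoxy-4-methylpentan-2-yl (E)-2-methylbut-2-enoate; 11 methoxyallene
Product: 14 (4R,5R,6R)-4-acetoxy-3,7,7-trimethoxy-5-(propan-2-yl)hepta-1,2-dien-6-yl (E)-2-methylbut-2-enoate, via lithiated methoxyallene 12 (not isolated), via lithium alkoxide 13 (not isolated)
Conditions: 11, n-BuLi, THF, −78 °C; 10, −78 °C; then Ac2O, −78 to 0 °C
Reagents that add atoms: acetic anhydride CC(=O)OC(C)=O
Why: 1,2-Addition of 1-lithio-1-methoxyallene (an acryloyl anion equivalent) to the aldehyde with acetylation of the lithium alkoxide in the same flask, in which Felkin–Anh attack anti to the C4–C5 bond is reinforced by 1,3-anti induction from the C5 acyloxy group of this anti-configured aldehyde and should give the 3,4-syn-3,5-anti isomer (C3 R), the immediate acetylation preventing tiglate migration from O5 to O3.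

**Step 6**
Reactants: 14 (4R,5R,6R)-4-acetoxy-3,7,7-trimethoxy-5-(propan-2-yl)hepta-1,2-dien-6-yl (E)-2-methylbut-2-enoate
Product: 16 (2R,3S,4R)-4-acetoxy-1,5-dioxo-3-(propan-2-yl)hept-6-en-2-yl (E)-2-methylbut-2-enoate, via vinyl ketone acetal 15 (not isolated)
Conditions: 50% aq. CF3CO2H, CHCl3, 0 °C to rt; toluene azeotrope
Reagents that add atoms: water O
Why: Acid hydrolysis of the allenyl enol ether (protonation at the central allene carbon, addition of water, loss of methanol) unveils the vinyl ketone, and continued exposure hydrolyses the deactivated α-acyloxy dimethyl acetal to the C6 aldehyde under conditions that carboxylic esters tolerate and that avoid base-mediated epimerisation at C3 and C5.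

**Step 7**
Reactants: 16 (2R,3S,4R)-4-acetoxy-1,5-dioxo-3-(propan-2-yl)hept-6-en-2-yl (E)-2-methylbut-2-enoate
Product: 17 (1R,2S,3R,6R)-3-acetoxy-6-hydroxy-5-methylidene-4-oxo-2-(propan-2-yl)cyclohexyl (E)-2-methylbut-2-enoate
Conditions: PMe3 (0.3 equiv), degassed t-AmOH, rt, 0.02 M
Reagents that add atoms: none
Why: PMe3 adds in conjugate fashion to the unsubstituted terminus C7, the β-phosphonium enolate attacks the C6 aldehyde through C1, and proton transfer assisted by the alcohol solvent followed by loss of PMe3 restores C1=C7 and returns the catalyst. The closest known reaction type is the phosphine-catalysed intramolecular Morita–Baylis–Hillman cyclisation of enone aldehydes to 2-methylene-3-hydroxycycloalkanones. The ring closes in a 6-(enolendo)-exo-trig mode, with the enolate C1=C2 inside the new ring and the C6=O outside it. The new stereocentre C6 is set under substrate control by the neighbouring C5 tiglate and need not be controlled, because both epimers lose it in step 9. The selectivity required is ring closure over intermolecular Rauhut–Currier or aldol oligomerisation, and it is secured by C1 being the only nucleophilic carbon the catalyst generates (so only the six-membered ring can form), by the high electrophilicity of the α-acyloxy aldehyde and by dilution. Migration of the tiglate between O5 and O6 at the alkoxide stage would be harmless, since step 8 acylates whichever hydroxyl is left.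

**Step 8**
Reactants: 17 (1R,2S,3R,6R)-3-acetoxy-6-hydroxy-5-methylidene-4-oxo-2-(propan-2-yl)cyclohexyl (E)-2-methylbut-2-enoate; 7 tiglic acid
Product: 19 (1R,2R,3S,4R)-4-acetoxy-6-methylidene-5-oxo-3-(propan-2-yl)cyclohexane-1,2-diyl bis[(E)-2-methylbut-2-enoate], via nitrobenzoic mixed anhydride 18 (not isolated)
Conditions: 7, 2-methyl-6-nitrobenzoic anhydride, Et3N, DMAP (0.2 equiv), CH2Cl2, rt
Reagents that add atoms: none
Why: Shiina esterification, in which tiglic acid and 2-methyl-6-nitrobenzoic anhydride form mixed anhydride 18 in the flask and DMAP passes its less hindered tigloyl group to the secondary allylic hydroxyl at room temperature, so that both C6 epimers and any material whose C5 tiglate has moved to O6 converge on the same 5,6-bis-tiglate.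

**Step 9**
Reactants: 19 (1R,2R,3S,4R)-4-acetoxy-6-methylidene-5-oxo-3-(propan-2-yl)cyclohexane-1,2-diyl bis[(E)-2-methylbut-2-enoate]
Product: 20 [(3S,4S,5R)-5-acetoxy-3-{[(E)-2-methylbut-2-enoyl]oxy}-6-oxo-4-(propan-2-yl)cyclohex-1-en-1-yl]methyl (E)-2-methylbut-2-enoate
Conditions: DABCO (20 mol%), THF, rt to 40 °C
Reagents that add atoms: none
Why: Amine-catalysed 1,3-transposition of a Morita–Baylis–Hillman ester (SN2' addition of DABCO at C7 with loss of the C6 tiglate, then SN2 return of tiglate at C7 with loss of DABCO), driven by formation of the conjugated trisubstituted C1=C6 enone and a primary ester, which erases the C6 stereocentre and leaves C3, C4 and C5 untouched.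

**Compound list**
1 | (S)-4-benzyl-1,3-thiazolidine-2-thione | S=C1SC[C@H](Cc2ccccc2)N1 | starting material
2 | 3-methylbutanoyl chloride | CC(C)CC(Cl)=O | starting material
3 | (S)-4-benzyl-3-(3-methylbutanoyl)-1,3-thiazolidine-2-thione | S=C1SC[C@H](Cc2ccccc2)N1C(=O)CC(C)C | intermediate
4 | 2,2-dimethoxyacetaldehyde | COC(OC)C=O | starting material
5 | (S)-4-benzyl-3-[(2S,3R)-4,4-dimethoxy-2-(propan-2-yl)-3-(trimethylsilyloxy)butanoyl]-1,3-thiazolidine-2-thione | S=C1SC[C@H](Cc2ccccc2)N1C(=O)[C@@H](C(C)C)[C@@H](O[Si](C)(C)C)C(OC)OC | intermediate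
6 | (S)-4-benzyl-3-[(2S,3R)-3-hydroxy-4,4-dimethoxy-2-(propan-2-yl)butanoyl]-1,3-thiazolidine-2-thione (anti aldol; C4 S, C5 R) | S=C1SC[C@H](Cc2ccccc2)N1C(=O)[C@@H](C(C)C)[C@@H](O)C(OC)OC | intermediate
7 | tiglic acid, (E)-2-methylbut-2-enoic acid | C/C=C(\C)C(=O)O | starting material
8 | (E)-2-methylbut-2-enoic 2,4,6-trichlorobenzoic anhydride | C/C=C(\C)C(=O)OC(=O)c1c(Cl)cc(Cl)cc1Cl | intermediate
9 | (2R,3S)-4-[(S)-4-benzyl-2-sulfanylidene-1,3-thiazolidin-3-yl]-1,1-dimethoxy-4-oxo-3-(propan-2-yl)butan-2-yl (E)-2-methylbut-2-enoate | S=C1SC[C@H](Cc2ccccc2)N1C(=O)[C@@H](C(C)C)[C@@H](OC(=O)/C(C)=C/C)C(OC)OC | intermediate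
10 | (2R,3S)-3-formyl-1,1-dimethoxy-4-methylpentan-2-yl (E)-2-methylbut-2-enoate (C3 aldehyde) | O=C[C@@H](C(C)C)[C@@H](OC(=O)/C(C)=C/C)C(OC)OC | intermediate
11 | methoxyallene (1-methoxypropa-1,2-diene) | COC=C=C | starting material
12 | 1-lithio-1-methoxyallene | [Li]C(OC)=C=C | intermediate
13 | lithium (4R,5R,6R)-3,7,7-trimethoxy-6-{[(E)-2-methylbut-2-enoyl]oxy}-5-(propan-2-yl)hepta-1,2-dien-4-olate | C=C=C(OC)[C@H](O[Li])[C@@H](C(C)C)[C@@H](OC(=O)/C(C)=C/C)C(OC)OC | intermediate
14 | (4R,5R,6R)-4-acetoxy-3,7,7-trimethoxy-5-(propan-2-yl)hepta-1,2-dien-6-yl (E)-2-methylbut-2-enoate (the descriptor at the isopropyl carbon changes by priority only) | C=C=C(OC)[C@H](OC(C)=O)[C@@H](C(C)C)[C@@H](OC(=O)/C(C)=C/C)C(OC)OC | intermediate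
15 | (2R,3S,4R)-4-acetoxy-1,1-dimethoxy-5-oxo-3-(propan-2-yl)hept-6-en-2-yl (E)-2-methylbut-2-enoate | C=CC(=O)[C@H](OC(C)=O)[C@@H](C(C)C)[C@@H](OC(=O)/C(C)=C/C)C(OC)OC | intermediate
16 | (2R,3S,4R)-4-acetoxy-1,5-dioxo-3-(propan-2-yl)hept-6-en-2-yl (E)-2-methylbut-2-enoate (acyclic vinyl ketone aldehyde, key-step precursor) | C=CC(=O)[C@H](OC(C)=O)[C@@H](C(C)C)[C@@H](OC(=O)/C(C)=C/C)C=O | intermediate
17 | (1R,2S,3R,6R)-3-acetoxy-6-hydroxy-5-methylidene-4-oxo-2-(propan-2-yl)cyclohexyl (E)-2-methylbut-2-enoate (key-step product; the C6 epimer serves equally) | C=C1[C@@H](O)[C@H](OC(=O)/C(C)=C/C)[C@H](C(C)C)[C@@H](OC(C)=O)C1=O | intermediate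
18 | (E)-2-methylbut-2-enoic 2-methyl-6-nitrobenzoic anhydride | C/C=C(\C)C(=O)OC(=O)c1c(C)cccc1[N+](=O)[O-] | intermediate
19 | (1R,2R,3S,4R)-4-acetoxy-6-methylidene-5-oxo-3-(propan-2-yl)cyclohexane-1,2-diyl bis[(E)-2-methylbut-2-enoate] (the C6 epimer serves equally) | C=C1[C@@H](OC(=O)/C(C)=C/C)[C@H](OC(=O)/C(C)=C/C)[C@H](C(C)C)[C@@H](OC(C)=O)C1=O | intermediate
20 | [(3S,4S,5R)-5-acetoxy-3-{[(E)-2-methylbut-2-enoyl]oxy}-6-oxo-4-(propan-2-yl)cyclohex-1-en-1-yl]methyl (E)-2-methylbut-2-enoate | C/C=C(\C)C(=O)OCC1=C[C@H](OC(=O)/C(C)=C/C)[C@H](C(C)C)[C@@H](OC(C)=O)C1=O | target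

**Total step count:** 9
**Longest linear sequence:** 9 steps (1 to 20)

**Three steps most likely to fail**

- **Step 7 (key step).** Intermolecular Rauhut–Currier or aldol oligomerisation of the vinyl ketone, or epimerisation α to the aldehyde by the basic zwitterion, may outrun ring closure. The fallback sets out from 16 and forms the same C1–C6 bond by a stoichiometric conjugate addition–aldol sequence. Me2AlSPh in CH2Cl2 at −78 °C delivers thiolate to C7, and the aluminium enolate closes onto the C6 aldehyde to give the β-hydroxy sulfide F1. One equivalent of mCPBA at −78 °C gives the sulfoxide F2. Warming F2 in toluene over CaCO3 effects syn-elimination across C1–C7, and the route is rejoined at 17.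

- **Step 2.** Soft enolisation of the β-branched imide may be sluggish, or coordination of the acetal oxygens to magnesium may erode anti or facial selectivity. The fallback sets out from 4 and purchased 3-methylbutanal and replaces auxiliary control by enamine catalysis. An L-proline-catalysed direct cross-aldol (DMF, 4 °C, slow addition of the donor) should give the anti hydroxy aldehyde F3, which is reduced in the same flask with NaBH4 to the diol F4. Silylation of the primary hydroxyl (t-BuMe2SiCl, imidazole) gives the silyl ether F5, Yamaguchi esterification with 7 gives the tiglate F6, HF·pyridine frees the primary alcohol F7, and Dess–Martin periodinane (NaHCO3 buffer) returns to the route at 10.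

- **Step 5.** Facial selectivity at C3 may be poor, or the basic organolithium may enolise the aldehyde and trigger β-elimination of the C5 tiglate. The fallback sets out from 10 and uses a non-basic, Lewis-acid-promoted addition, for which the reinforcing Felkin and 1,3-anti preferences of anti-configured β-oxygenated aldehydes are best established. (Z)-Bu3SnCH2CH=CHOSiMe2t-Bu with BF3·OEt2 in CH2Cl2 at −78 °C should give the syn silyloxy carbinol F8. Acetylation (Ac2O, pyridine, DMAP) gives the acetate F9, HF·pyridine gives the allylic alcohol F10, and Dess–Martin periodinane oxidises C2 to the vinyl ketone. The route is rejoined at 15, which is then taken through the aqueous acid treatment of step 6.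

**Further compounds**
F1 | step 7 | 3-acetoxy-6-hydroxy-1-(phenylsulfanylmethyl)-2-oxo-4-(propan-2-yl)cyclohexan-5-yl tiglate (route locants; C3 R, C4 S, C5 R; mixture at C1 and C6) | C1(CSc2ccccc2)C(O)[C@H](OC(=O)/C(C)=C/C)[C@H](C(C)C)[C@@H](OC(C)=O)C1=O
F2 | step 7 | the corresponding phenyl sulfoxide (mixture at C1, C6 and sulfur) | C1(CS(=O)c2ccccc2)C(O)[C@H](OC(=O)/C(C)=C/C)[C@H](C(C)C)[C@@H](OC(C)=O)C1=O
F3 | step 2 | (2S,3R)-3-hydroxy-4,4-dimethoxy-2-(propan-2-yl)butanal | O=C[C@@H](C(C)C)[C@@H](O)C(OC)OC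
F4 | step 2 | (2R,3R)-4,4-dimethoxy-2-(propan-2-yl)butane-1,3-diol | OC[C@@H](C(C)C)[C@@H](O)C(OC)OC
F5 | step 2 | (2R,3R)-4-[(tert-butyldimethylsilyl)oxy]-1,1-dimethoxy-3-(propan-2-yl)butan-2-ol | CC(C)(C)[Si](C)(C)OC[C@@H](C(C)C)[C@@H](O)C(OC)OC
F6 | step 2 | (2R,3R)-4-[(tert-butyldimethylsilyl)oxy]-1,1-dimethoxy-3-(propan-2-yl)butan-2-yl (E)-2-methylbut-2-enoate | CC(C)(C)[Si](C)(C)OC[C@@H](C(C)C)[C@@H](OC(=O)/C(C)=C/C)C(OC)OC
F7 | step 2 | (2R,3R)-4-hydroxy-1,1-dimethoxy-3-(propan-2-yl)butan-2-yl (E)-2-methylbut-2-enoate | OC[C@@H](C(C)C)[C@@H](OC(=O)/C(C)=C/C)C(OC)OC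
F8 | step 5 | (3R,4R,5R,6R)-3-[(tert-butyldimethylsilyl)oxy]-4-hydroxy-7,7-dimethoxy-5-(propan-2-yl)hept-1-en-6-yl (E)-2-methylbut-2-enoate | C=C[C@@H](O[Si](C)(C)C(C)(C)C)[C@H](O)[C@@H](C(C)C)[C@@H](OC(=O)/C(C)=C/C)C(OC)OC
F9 | step 5 | (3R,4R,5R,6R)-4-acetoxy-3-[(tert-butyldimethylsilyl)oxy]-7,7-dimethoxy-5-(propan-2-yl)hept-1-en-6-yl (E)-2-methylbut-2-enoate | C=C[C@@H](O[Si](C)(C)C(C)(C)C)[C@H](OC(C)=O)[C@@H](C(C)C)[C@@H](OC(=O)/C(C)=C/C)C(OC)OC
F10 | step 5 | (3R,4R,5R,6R)-4-acetoxy-3-hydroxy-7,7-dimethoxy-5-(propan-2-yl)hept-1-en-6-yl (E)-2-methylbut-2-enoate | C=C[C@@H](O)[C@H](OC(C)=O)[C@@H](C(C)C)[C@@H](OC(=O)/C(C)=C/C)C(OC)OC
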